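A leftover comes first: if each coupling partner takes one starting material and nothing else consumes either, 40.0% of the starting material charged stays over in the four flasks asked about, and target stops at a ceiling of 60.0%.

| setting | epsilon | gamma | zeta | midnight | spring | dawn | autumn |
|---|---|---|---|---|---|---|---|
| starting material | 0.0050 M | 0.020 M | 0.010 M | 0.010 M | 0.010 M | 0.010 M | 0.010 M |
| coupling partner | 0.60 equiv | 0.60 equiv | 0.30 equiv | 0.600 equiv | 0.600 equiv | 0.600 equiv | 0.600 equiv |
| temperature | 20 °C | 53 °C | 20 °C | 5 °C |  | 65 °C | 35 °C |
| remark | run made earlier | run made earlier | run made earlier |  | at 5 °C until 1.5 h, from then on at 65 °C |  |  |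
| time |  |  |  | 5.0 h | 5.0 h | 5.0 h | 5.0 h |

- epsilon (time / min: target / %): 12.0: 8.3; 25.0: 16.4; 40.0: 22.9; 60.0: 29.4; 80.0: 34.5
- gamma (time / min: target / %): 2.50: 36.1; 5.00: 46.8; 8.00: 51.4; 12.0: 54.1; 15.0: 56.5
- zeta (time / min: target / %): 20.0: 12.0; 40.0: 18.5; 60.0: 22.5; 80.0: 24.9

(each reading ± 0.5 percentage points)

- the analysis behind the earlier runs scatters by 0.5 percentage points, standard deviation

- which flask leads in amount of target, in percent of the starting material charged ("all alike" within 1.5 percentage points) (midnight / spring / dawn / autumn / all alike)
- how much target is there at the end, in percent of the starting material charged: midnight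
- how much target is there at the end, in percent of the starting material charged: spring
- how much target is there at the end, in percent of the starting material charged: dawn
- how much target is there at the end, in percent of the starting material charged: autumn

So I ask how near that ceiling each flask gets. For a second-order coupling I use the turnover count: the rate constant k, times the starting excess [starting material] minus [coupling partner], times time. With E the exponential of the count and e the equivalents, the target fraction is e(E − 1)/(E − e).

The last epsilon reading gives k = 2.70 M⁻¹ min⁻¹. The last zeta reading, with a different charge at the same temperature, gives 2.65 M⁻¹ min⁻¹, so I keep the form. The first gamma reading gives 23.6 M⁻¹ min⁻¹, so these readings put the activation energy at 52.2 kJ mol⁻¹ and k at 5 °C at 0.851 M⁻¹ min⁻¹.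

Midnight therefore counts at 0.204 h⁻¹, and the turnover count 1.02 gives 49.0%, below the ceiling. Autumn counts 9.21, dawn counts more, and spring counts 39.3 in its hot stretch, so by the count these three flasks come close to the ceiling. But gamma at 15.0 min reads 56.5% where the count gives 58.5%, lower by 2 percentage points. So I put autumn, dawn and spring slightly under the ceiling and cannot rank these three flasks.

The forecast names autumn, with midnight 49%, autumn 50%, spring 6% and dawn 5%, the last two far under my figures, on its ground that dawn and spring “sit hot for hours, so target probably decays heavily”, and it calls its range for these two flasks wide.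

The flasks give midnight 46.8%, spring 53.8%, dawn 53.1% and autumn 57.0%, so autumn leads.

    starting material + coupling partner ⇌ target + released group (K = 52.0, k = 49.0 M⁻¹ h⁻¹, Ea = 54.0 kJ mol⁻¹, ΔH = 3.00 kJ mol⁻¹)
    starting material + released group → side product (k = 13.0 M⁻¹ h⁻¹, Ea = 59.0 kJ mol⁻¹)
    (constants at 5 °C)

Midnight holds 10.3% side product at 5.00 h, and its target stands under my figure. The neighbour is spring read at 80 min, before the change at 1.5 h, so this flask is still at 5 °C. Its count is 0.272, which gives 26.3% target. That flask holds 25.5% target, with 1.94% side product.

(The readings come from a simulation on assumed constants.)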